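**Retrosynthetic overview**
- Feature: if C7 of the acrylate arm is read as an aldehyde, ring C1–C6 is a cyclohex-1-ene-1-carbaldehyde. C7, C1 and C6 are then the carbonyl, α- and β-carbons of an enal, and C2 is a spent aldehyde carbon. A second carboxyl on C5 makes it a malonate donor, so C5 (donor), C6 (acceptor), C1 (donor) and C2 (acceptor) alternate.
- Late disconnections: benzyl and tert-butyl groups (Lewis acid); C3 CO2H back to CH2OTBS (oxidation); C5–H back to C5(CO2allyl)2 (deallylation, decarboxylation); C7=C8 (Horner–Wadsworth–Emmons reaction with the phosphonoacetate of protected (R)-danshensu).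
- Key disconnection: C5–C6 and C1=C2 open to a C2–C5 aldehyde malonate and tert-butyl (E)-4-oxobut-2-enoate (iminium Michael addition, then enamine aldol condensation).
- The aldehyde malonate comes from an arylidene malonate and 3-silyloxypropanal by an enamine Michael addition that sets C3 and C4. Both amine-catalysed steps call for the (R)-catalyst.
- Ring order: the two catechol rings are bought. The cyclohexene is the only ring made, and it is made in the key step.

Key step: step 5

Locants used throughout: ring C1 (bears the arm C7=C8–C9), C2 (=CH), C3, C4 (aryl), C5, C6.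
Assumption: the sense of induction in steps 2 and 5 is taken from the usual shielding model of diarylprolinol silyl ethers, in which the partner approaches the E-enamine or the E,s-trans iminium ion on the face away from the CPh2(OTMS) group. Applied to both steps, this model puts the C3 arm and the C6 ester cis to each other and trans to the aryl group with a single antipode, the (R)-catalyst.

**Step 1**
Reactants: 1 3,4-bis(benzyloxy)benzaldehyde; 2 diallyl malonate
Product: 3 diallyl 2-[3,4-bis(benzyloxy)benzylidene]malonate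
Conditions: piperidine (10 mol %), AcOH (10 mol %), toluene, reflux, Dean–Stark
Reagents that add atoms: none
Why: Knoevenagel condensation of a non-enolisable aromatic aldehyde with a malonate under piperidinium acetate catalysis and azeotropic removal of water is routine, and no alkene geometry is at stake because the two esters are alike.

**Step 2**
Reactants: 3 diallyl 2-[3,4-bis(benzyloxy)benzylidene]malonate; 4 3-(tert-butyldimethylsilyloxy)propanal
Product: 5 diallyl 2-[(1S,2R)-1-[3,4-bis(benzyloxy)phenyl]-3-(tert-butyldimethylsilyloxy)-2-formylpropyl]malonate (C2–C5 aldehyde malonate; C3 R and C4 S)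
Conditions: 4 (3 equiv), (R)-α,α-diphenylprolinol trimethylsilyl ether (20 mol %), PhCO2H (20 mol %), CHCl3 (2 M), rt
Reagents that add atoms: none
Why: Enamine-catalysed Michael addition of an aldehyde to an arylidene malonate is a known reaction of diarylprolinol silyl ethers, a catalyst class that also accepts β-silyloxy aldehydes as donors, and attack on the anti E-enamine of 4 on the face away from the CPh2(OTMS) group through a synclinal open transition state should give the syn adduct (C3 R, C4 S), which becomes the trans relation in the ring.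

**Step 3**
Reactants: 6 2,2-dimethoxyacetaldehyde (commercial 60 % aqueous solution); 7 (tert-butoxycarbonylmethylene)triphenylphosphorane
Product: 8 tert-butyl (E)-4,4-dimethoxybut-2-enoate
Conditions: CH2Cl2, 0 °C → rt
Reagents that add atoms: none
Why: Wittig olefination with a stabilised ylide tolerates the water of the aldehyde solution and should give the E-enoate.

**Step 4**
Reactants: 8 tert-butyl (E)-4,4-dimethoxybut-2-enoate
Product: 9 tert-butyl (E)-4-oxobut-2-enoate
Conditions: 1 M aq HCl, THF, rt
Reagents that add atoms: water, O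
Why: Acid-catalysed hydrolysis of a dimethyl acetal in dilute aqueous acid at room temperature is much faster than loss of a tert-butyl ester, and the E-alkene is the stable geometry.

**Step 5**
Reactants: 5 diallyl 2-[(1S,2R)-1-[3,4-bis(benzyloxy)phenyl]-3-(tert-butyldimethylsilyloxy)-2-formylpropyl]malonate; 9 tert-butyl (E)-4-oxobut-2-enoate
Product: 12 1,1-diallyl 2-tert-butyl (2S,5R,6R)-6-[3,4-bis(benzyloxy)phenyl]-5-[(tert-butyldimethylsilyloxy)methyl]-3-formylcyclohex-3-ene-1,1,2-tricarboxylate (cyclohexene-1-carbaldehyde with C5 gem-diester; route locants C3 R C4 R C6 S), via Michael adduct dialdehyde 10 (not isolated), via aldol 11 (not isolated)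
Conditions: 9 (1.5 equiv), (R)-α,α-diphenylprolinol trimethylsilyl ether (20 mol %), LiOAc (20 mol %), CH2Cl2–EtOH 9:1, 0 °C → rt
Reagents that add atoms: none
Why: The catalyst condenses with the unhindered enal 9 to an E,s-trans iminium ion, the lithium-assisted enolate at C5 of 5 adds to its ester-bearing β-carbon (C5–C6, enamine of 10), the enamine carbon C1 attacks the tethered C2 aldehyde (aldol 11), and loss of water with hydrolysis of the iminium ion frees the catalyst and enal 12 (C1=C2). The closest known reaction type is the amine-catalysed Michael–aldol condensation domino of aldehyde-tethered 2-substituted malonates with enals, which builds cyclopentene and cyclohexene carbaldehydes that carry a gem-diester quaternary carbon. The one ring closed, the cyclohexene, forms by a 6-(enolexo)-exo-trig aldol. C6 is the only new stereocentre and is set by the catalyst: the CPh2(OTMS) group of the (R)-antipode covers the Si face of the β-carbon, C5 arrives on the Re face, and C6 becomes S with its ester cis to the C3 arm and trans to the C4 aryl, the pairing of centres that one antipode gives when it controls an enamine Michael and an iminium Michael step in turn. The step needs chemoselectivity (the amine must activate 9 and not the α-branched aldehyde of 5, which steric hindrance secures, and 9 has no γ-hydrogen for dienamine formation), regioselectivity (iminium activation makes the carbon β to the aldehyde, not the one β to the ester, the acceptor) and site selectivity in the donor (only the malonate C–H is acidic enough for acetate). The irreversible dehydration should draw the reversible and sterically costly Michael addition forward.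

**Step 6**
Reactants: 13 (R)-danshensu, (R)-3-(3,4-dihydroxyphenyl)-2-hydroxypropanoic acid
Product: 14 benzyl (R)-3-[3,4-bis(benzyloxy)phenyl]-2-hydroxypropanoate
Conditions: BnBr (3.3 equiv), K2CO3 (3.5 equiv), DMF, rt, argon
Reagents that add atoms: benzyl bromide, BrCc1ccccc1
Why: In this Williamson-type O-alkylation the carbonate deprotonates only the carboxyl and the two phenols, so the secondary alcohol should stay free and the untouched stereocentre keeps its R configuration.

**Step 7**
Reactants: 14 benzyl (R)-3-[3,4-bis(benzyloxy)phenyl]-2-hydroxypropanoate; 15 diethylphosphonoacetic acid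
Product: 16 benzyl (R)-3-[3,4-bis(benzyloxy)phenyl]-2-[2-(diethoxyphosphoryl)acetoxy]propanoate
Conditions: DCC, DMAP (10 mol %), CH2Cl2, 0 °C → rt
Reagents that add atoms: none
Why: Steglich esterification acylates the secondary alcohol without breaking the C–O bond at the stereocentre, so the R configuration is retained.

**Step 8**
Reactants: 12 cyclohexene-1-carbaldehyde with C5 gem-diester; 16 danshensu phosphonoacetate
Product: 17 benzyl (R)-2-{(E)-3-[(3R,4R,6S)-5,5-bis(allyloxycarbonyl)-4-[3,4-bis(benzyloxy)phenyl]-6-(tert-butoxycarbonyl)-3-[(tert-butyldimethylsilyloxy)methyl]cyclohex-1-en-1-yl]acryloyloxy}-3-[3,4-bis(benzyloxy)phenyl]propanoate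
Conditions: LiCl, iPr2NEt, MeCN, 0 °C → rt
Reagents that add atoms: none
Why: In the Horner–Wadsworth–Emmons reaction under Masamune–Roush conditions the lithium-chelated phosphonoacetate is deprotonated by an amine too weak to enolise C6–H, C3–H or the lactate α-hydrogen, and it should give the E C7=C8 alkene.

**Step 9**
Reactants: 17 dienoate with C5 gem-diallyl ester
Product: 19 (1R,2R,5R,6S)-3-{(E)-3-[(R)-1-benzyloxy-3-[3,4-bis(benzyloxy)phenyl]-1-oxopropan-2-yloxy]-3-oxoprop-1-enyl}-6-[3,4-bis(benzyloxy)phenyl]-2-(tert-butoxycarbonyl)-5-[(tert-butyldimethylsilyloxy)methyl]cyclohex-3-ene-1-carboxylic acid (C5 monoacid; route locants C3 R C4 S C5 R C6 R), via malonic acid 18 (not isolated)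
Conditions: Pd(PPh3)4 (5 mol %), PhNHMe (4 equiv), THF, rt; 1 M KHSO4 wash; then toluene, 100 °C
Reagents that add atoms: none
Why: Tsuji–Trost deallylation (π-allyl formation with zerovalent palladium, capture by the aniline) frees the malonic acid under neutral conditions, its thermal decarboxylation gives an exocyclic enediol, and kinetic axial protonation of that enediol anti to the C6 ester, which A(1,2) strain against the C1 arm holds pseudoaxial, should place the C5 carboxyl equatorial, cis to C6 and trans to the aryl (5R), which is also the more stable epimer.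

**Step 10**
Reactants: 19 C5 monoacid silyl ether
Product: 20 the corresponding C3 hydroxymethyl compound (C3 R, C4 S, C5 R, C6 R, lactate R)
Conditions: HF·pyridine, pyridine, THF, 0 °C → rt
Reagents that add atoms: none
Why: Fluoride cleavage of a primary TBS ether in a buffered acidic medium generates no alkoxide, so the esters, the benzyl ethers and the base-sensitive C3 and C6 centres should be left alone.

**Step 11**
Reactants: 20 C3 hydroxymethyl compound
Product: 21 the C3,C5-diacid (C3 R, C4 S, C5 R, C6 R, lactate R; C6 tert-butyl ester, five benzyl groups)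
Conditions: TEMPO (20 mol %), PhI(OAc)2 (2.5 equiv), MeCN–H2O 1:1, rt
Reagents that add atoms: water, O
Why: Oxoammonium oxidation (TEMPO with PhI(OAc)2) takes the primary alcohol through the aldehyde hydrate to the acid in a weakly acidic medium, so the β,γ-unsaturated aldehyde should be consumed before C3 can epimerise or the alkene can migrate.

**Step 12**
Reactants: 21 protected C3,C5-diacid
Product: 22 (R)-2-{(E)-3-[(3R,4S,5R,6R)-3,5,6-tricarboxy-4-(3,4-dihydroxyphenyl)cyclohex-1-en-1-yl]acryloyloxy}-3-(3,4-dihydroxyphenyl)propanoic acid (CNP0327643.1)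
Conditions: BCl3 (1 M in CH2Cl2, excess), C6HMe5 (excess), CH2Cl2, −78 → 0 °C; THF–H2O quench
Reagents that add atoms: none
Why: In this Lewis-acid dealkylation BCl3 ionises the four aryl benzyl ethers, the benzyl ester and the tert-butyl ester while pentamethylbenzene traps the benzyl cations, the lactate-type ester cannot ionise next to its carbonyl group, the alkenes that rule out hydrogenolysis are untouched, and no base is present to disturb C3, C5 or C6.

**Compound list**
1 | 3,4-bis(benzyloxy)benzaldehyde | O=Cc1ccc(OCc2ccccc2)c(OCc2ccccc2)c1 | starting material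
2 | diallyl malonate | C=CCOC(=O)CC(=O)OCC=C | starting material
3 | diallyl 2-[3,4-bis(benzyloxy)benzylidene]malonate | C=CCOC(=O)C(=Cc1ccc(OCc2ccccc2)c(OCc2ccccc2)c1)C(=O)OCC=C | intermediate
4 | 3-(tert-butyldimethylsilyloxy)propanal | O=CCCO[Si](C)(C)C(C)(C)C | starting material
5 | diallyl 2-[(1S,2R)-1-[3,4-bis(benzyloxy)phenyl]-3-(tert-butyldimethylsilyloxy)-2-formylpropyl]malonate | O=C[C@@H](CO[Si](C)(C)C(C)(C)C)[C@H](c1ccc(OCc2ccccc2)c(OCc2ccccc2)c1)C(C(=O)OCC=C)C(=O)OCC=C | intermediate
6 | 2,2-dimethoxyacetaldehyde | COC(OC)C=O | starting material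
7 | (tert-butoxycarbonylmethylene)triphenylphosphorane | CC(C)(C)OC(=O)C=P(c1ccccc1)(c1ccccc1)c1ccccc1 | starting material
8 | tert-butyl (E)-4,4-dimethoxybut-2-enoate | COC(OC)/C=C/C(=O)OC(C)(C)C | intermediate
9 | tert-butyl (E)-4-oxobut-2-enoate | O=C/C=C/C(=O)OC(C)(C)C | intermediate
10 | diallyl 2-[(1R,2R)-1-[3,4-bis(benzyloxy)phenyl]-3-(tert-butyldimethylsilyloxy)-2-formylpropyl]-2-[(S)-1-tert-butoxy-1,4-dioxobutan-2-yl]malonate (open Michael adduct, present as its catalyst enamine, drawn as the free dialdehyde) | O=C[C@@H](CO[Si](C)(C)C(C)(C)C)[C@H](c1ccc(OCc2ccccc2)c(OCc2ccccc2)c1)C(C(=O)OCC=C)(C(=O)OCC=C)[C@H](CC=O)C(=O)OC(C)(C)C | intermediate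
11 | β-hydroxy aldehyde from the ring-closing aldol, configured as 12 at C3, C4 and C6; C1 and C2 undefined and lost on dehydration | O=CC1C(O)[C@@H](CO[Si](C)(C)C(C)(C)C)[C@H](c2ccc(OCc3ccccc3)c(OCc3ccccc3)c2)C(C(=O)OCC=C)(C(=O)OCC=C)[C@H]1C(=O)OC(C)(C)C | intermediate
12 | 1,1-diallyl 2-tert-butyl (2S,5R,6R)-6-[3,4-bis(benzyloxy)phenyl]-5-[(tert-butyldimethylsilyloxy)methyl]-3-formylcyclohex-3-ene-1,1,2-tricarboxylate | O=CC1=C[C@@H](CO[Si](C)(C)C(C)(C)C)[C@H](c2ccc(OCc3ccccc3)c(OCc3ccccc3)c2)C(C(=O)OCC=C)(C(=O)OCC=C)[C@H]1C(=O)OC(C)(C)C | intermediate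
13 | (R)-danshensu | O[C@H](Cc1ccc(O)c(O)c1)C(=O)O | starting material
14 | benzyl (R)-3-[3,4-bis(benzyloxy)phenyl]-2-hydroxypropanoate | O[C@H](Cc1ccc(OCc2ccccc2)c(OCc2ccccc2)c1)C(=O)OCc1ccccc1 | intermediate
15 | diethylphosphonoacetic acid | CCOP(=O)(CC(=O)O)OCC | starting material
16 | benzyl (R)-3-[3,4-bis(benzyloxy)phenyl]-2-[2-(diethoxyphosphoryl)acetoxy]propanoate | CCOP(=O)(CC(=O)O[C@H](Cc1ccc(OCc2ccccc2)c(OCc2ccccc2)c1)C(=O)OCc1ccccc1)OCC | intermediate
17 | dienoate, (3R,4R,6S)-ring with 5,5-bis(allyloxycarbonyl), 6-tert-butoxycarbonyl and 3-CH2OTBS, (E)-acrylate of 14 | O=C(/C=C/C1=C[C@@H](CO[Si](C)(C)C(C)(C)C)[C@H](c2ccc(OCc3ccccc3)c(OCc3ccccc3)c2)C(C(=O)OCC=C)(C(=O)OCC=C)[C@H]1C(=O)OC(C)(C)C)O[C@H](Cc1ccc(OCc2ccccc2)c(OCc2ccccc2)c1)C(=O)OCc1ccccc1 | intermediate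
18 | C5 malonic acid, as 17 with 5,5-dicarboxy (3R,4R,6S) | O=C(/C=C/C1=C[C@@H](CO[Si](C)(C)C(C)(C)C)[C@H](c2ccc(OCc3ccccc3)c(OCc3ccccc3)c2)C(C(=O)O)(C(=O)O)[C@H]1C(=O)OC(C)(C)C)O[C@H](Cc1ccc(OCc2ccccc2)c(OCc2ccccc2)c1)C(=O)OCc1ccccc1 | intermediate
19 | C5 monoacid (3R,4S,5R,6R), 3-CH2OTBS, 6-tert-butyl ester | O=C(/C=C/C1=C[C@@H](CO[Si](C)(C)C(C)(C)C)[C@H](c2ccc(OCc3ccccc3)c(OCc3ccccc3)c2)[C@@H](C(=O)O)[C@H]1C(=O)OC(C)(C)C)O[C@H](Cc1ccc(OCc2ccccc2)c(OCc2ccccc2)c1)C(=O)OCc1ccccc1 | intermediate
20 | C3 hydroxymethyl C5 acid (3R,4S,5R,6R) | O=C(/C=C/C1=C[C@@H](CO)[C@H](c2ccc(OCc3ccccc3)c(OCc3ccccc3)c2)[C@@H](C(=O)O)[C@H]1C(=O)OC(C)(C)C)O[C@H](Cc1ccc(OCc2ccccc2)c(OCc2ccccc2)c1)C(=O)OCc1ccccc1 | intermediate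
21 | C3,C5-diacid (3R,4S,5R,6R), 6-tert-butyl ester, five benzyl groups | O=C(/C=C/C1=C[C@@H](C(=O)O)[C@H](c2ccc(OCc3ccccc3)c(OCc3ccccc3)c2)[C@@H](C(=O)O)[C@H]1C(=O)OC(C)(C)C)O[C@H](Cc1ccc(OCc2ccccc2)c(OCc2ccccc2)c1)C(=O)OCc1ccccc1 | intermediate
22 | (R)-2-{(E)-3-[(3R,4S,5R,6R)-3,5,6-tricarboxy-4-(3,4-dihydroxyphenyl)cyclohex-1-en-1-yl]acryloyloxy}-3-(3,4-dihydroxyphenyl)propanoic acid | O=C(/C=C/C1=C[C@@H](C(=O)O)[C@H](c2ccc(O)c(O)c2)[C@@H](C(=O)O)[C@H]1C(=O)O)O[C@H](Cc1ccc(O)c(O)c1)C(=O)O | target

**Total step count:** 12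
**Longest linear sequence:** 8 steps (1, 2, 5, 8, 9, 10, 11, 12)

**Steps most likely to fail**

**Step 5.**
- What may go wrong: the crowded tertiary malonate carbon may add to the iminium ion too slowly or reversibly. Oligomerisation of the enal, retro-Michael cleavage of the donor, epimerisation at C3 or loss of silanol from the β-silyloxy aldehyde could then overtake ring closure. Facial selectivity at C6 may also erode if the resident C3 and C4 centres oppose the catalyst.
- Fallback (sets out from 5, comes back at 10 and through it at 12): the two bonds are made in separate operations with a true enolate as donor. The aldehyde of 5 is masked with TMSOMe and catalytic TMSOTf (CH2Cl2, −78 °C) as the dimethyl acetal F1. Its malonate is deprotonated under solid–liquid phase transfer (Cs2CO3, N-benzylcinchonidinium chloride, toluene, −20 °C) and added to 9. Attack goes β to the aldehyde, the stronger acceptor, and gives the acetal aldehyde F2. C6 is then under the joint control of the chiral cation and C4, and the epimers can be separated after ring closure. LiBF4 in wet MeCN frees dialdehyde 10, and dibenzylammonium trifluoroacetate (toluene, 50 °C) closes it by aldol condensation to 12.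

**Step 2.**
- What may go wrong: the electron-rich arylidene malonate is a weak acceptor. The addition may be slow enough for self-aldol reaction of 4, loss of silanol and epimerisation at C3 to compete.
- Fallback (sets out from 1 and 2, comes back at 5): C4 and C3 are set in two separate catalytic steps. Wittig reaction of 1 with (triphenylphosphoranylidene)acetaldehyde (toluene, 80 °C) gives (E)-3-[3,4-bis(benzyloxy)phenyl]acrylaldehyde F3. Iminium-catalysed addition of 2 with the (R)-catalyst (EtOH, 0 °C), a well-tried reaction of cinnamaldehydes, gives the (S)-aldehyde F4 and sets C4. Enamine α-hydroxymethylation with aqueous formaldehyde follows under the (S)-catalyst (toluene, pH 7 buffer). The other antipode is needed here because electrophile and chain have changed roles. This gives the hydroxy aldehyde F5 and sets C3. F5 is silylated at once (TBSCl, imidazole, CH2Cl2, 0 °C) to 5.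

**Step 9.**
- What may go wrong: the enediol may be protonated on the wrong face, through the conformer with the aryl group axial. The C1=C2 alkene may also migrate into conjugation with the C6 ester during heating.
- Fallback (sets out from 17, comes back at 22): the C5 carboxyl that is to be kept is tied to the C6 carboxyl before CO2 is lost. TMSOTf and 2,6-lutidine (CH2Cl2, 0 °C, aqueous work-up) cleave only the tert-butyl ester and give the C6 acid F6. Pd(PPh3)4 and PhNHMe then free the triacid F7. DCC (1 equiv, THF, 0 °C) closes the five-membered anhydride between C6 and the cis carboxyl on C5. The remaining carboxyl, now α to an anhydride carbonyl, is lost on gentle warming, and the enol should be protonated to the less strained cis-fused anhydride F8. HF·pyridine followed by water gives the diacid alcohol F9. TEMPO and PhI(OAc)2 as in step 11 give the triacid F10, and BCl3 with C6HMe5 as in step 12 gives 22.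

**Further compounds**
F1 | step 5 | diallyl 2-[(1S,2R)-1-[3,4-bis(benzyloxy)phenyl]-2-[(tert-butyldimethylsilyloxy)methyl]-3,3-dimethoxypropyl]malonate | COC(OC)[C@@H](CO[Si](C)(C)C(C)(C)C)[C@H](c1ccc(OCc2ccccc2)c(OCc2ccccc2)c1)C(C(=O)OCC=C)C(=O)OCC=C
F2 | step 5 | dimethyl acetal (at C2) of dialdehyde 10 | COC(OC)[C@@H](CO[Si](C)(C)C(C)(C)C)[C@H](c1ccc(OCc2ccccc2)c(OCc2ccccc2)c1)C(C(=O)OCC=C)(C(=O)OCC=C)[C@H](CC=O)C(=O)OC(C)(C)C
F3 | step 2 | (E)-3-[3,4-bis(benzyloxy)phenyl]acrylaldehyde | O=C/C=C/c1ccc(OCc2ccccc2)c(OCc2ccccc2)c1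
F4 | step 2 | diallyl 2-[(S)-1-[3,4-bis(benzyloxy)phenyl]-3-oxopropyl]malonate | O=CC[C@H](c1ccc(OCc2ccccc2)c(OCc2ccccc2)c1)C(C(=O)OCC=C)C(=O)OCC=C
F5 | step 2 | diallyl 2-[(1S,2R)-1-[3,4-bis(benzyloxy)phenyl]-2-formyl-3-hydroxypropyl]malonate | O=C[C@@H](CO)[C@H](c1ccc(OCc2ccccc2)c(OCc2ccccc2)c1)C(C(=O)OCC=C)C(=O)OCC=C
F6 | step 9 | C6 acid, as 17 with 6-carboxy (3R,4R,6S) | O=C(/C=C/C1=C[C@@H](CO[Si](C)(C)C(C)(C)C)[C@H](c2ccc(OCc3ccccc3)c(OCc3ccccc3)c2)C(C(=O)OCC=C)(C(=O)OCC=C)[C@H]1C(=O)O)O[C@H](Cc1ccc(OCc2ccccc2)c(OCc2ccccc2)c1)C(=O)OCc1ccccc1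
F7 | step 9 | C5,C5,C6-triacid (3R,4R,6S) | O=C(/C=C/C1=C[C@@H](CO[Si](C)(C)C(C)(C)C)[C@H](c2ccc(OCc3ccccc3)c(OCc3ccccc3)c2)C(C(=O)O)(C(=O)O)[C@H]1C(=O)O)O[C@H](Cc1ccc(OCc2ccccc2)c(OCc2ccccc2)c1)C(=O)OCc1ccccc1
F8 | step 9 | cis-fused C5/C6 cyclic anhydride (3R,4S,5R,6R) | O=C(/C=C/C1=C[C@@H](CO[Si](C)(C)C(C)(C)C)[C@H](c2ccc(OCc3ccccc3)c(OCc3ccccc3)c2)[C@H]2C(=O)OC(=O)[C@@H]12)O[C@H](Cc1ccc(OCc2ccccc2)c(OCc2ccccc2)c1)C(=O)OCc1ccccc1
F9 | step 9 | C5,C6-diacid with C3 hydroxymethyl (3R,4S,5R,6R) | O=C(/C=C/C1=C[C@@H](CO)[C@H](c2ccc(OCc3ccccc3)c(OCc3ccccc3)c2)[C@@H](C(=O)O)[C@H]1C(=O)O)O[C@H](Cc1ccc(OCc2ccccc2)c(OCc2ccccc2)c1)C(=O)OCc1ccccc1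
F10 | step 9 | C3,C5,C6-triacid with five benzyl groups (3R,4S,5R,6R) | O=C(/C=C/C1=C[C@@H](C(=O)O)[C@H](c2ccc(OCc3ccccc3)c(OCc3ccccc3)c2)[C@@H](C(=O)O)[C@H]1C(=O)O)O[C@H](Cc1ccc(OCc2ccccc2)c(OCc2ccccc2)c1)C(=O)OCc1ccccc1
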